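**Retrosynthetic overview**

1. Feature: the only ring is a cyclohexene whose trisubstituted C1=C2 bond carries one carbon on C1 (alkyne carbon Ca) and H on C2, followed by four contiguous oxygenated stereocentres C3(OAc), C4(OMe), C5(OH), C6(OH). This is a carbasugar alkene: ring C3–C6 = C1–C4 of D-galactose, ring C1 = sugar C5, Ca = sugar C6.
2. Late disconnections: C5/C6 acetonide and C3 acetate; the Cb–C(sp2) bond by Sonogashira coupling of ring enyne 19 with bromodiene 23 (from 2-methylbut-3-yn-2-ol and 2,3-dibromopropene); Ca≡Cb by one-carbon homologation of a C1 formyl group, so the ring–alkyne bond is never made by a coupling.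
3. Key disconnection: C1=C2 by ring-closing metathesis of 1,7-diene 15 (vinyl group on C3, 1,1-disubstituted alkene on C6); this is the only carbocycle-forming step.
4. Diene 15 from phenyl 1-thio-β-D-galactopyranoside: 3,4-acetonide, 6-O-silyl, 2-O-methyl, lactone, Weinreb amide (frees O5–H alone), C5 ketone to methylidene, vinyl ketone, chelation-controlled reduction that sets C3.
5. Ring order: dioxolane (protecting ring, step 1), cyclohexene (step 12), dioxolane opened (step 21).

Key step: step 12

Remark: phenyl 1-thio-β-D-galactopyranoside is taken as the commercial form of D-galactose whose anomeric group can be removed under neutral conditions. Compounds 1–10 use sugar numbering; 13–15 are numbered as oct-1-ene chains, whose C3–C6 become ring C3–C6 and whose C7 becomes ring C1.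

**Route**

Step 1
Reactants: 1 phenyl 1-thio-β-D-galactopyranoside
Product: 3 phenyl 3,4-O-isopropylidene-1-thio-β-D-galactopyranoside, via 6-O-methoxyisopropyl mixed acetal 2 (not isolated)
Conditions: Me2C(OMe)2, CSA (cat.), acetone, rt; Et3N; then MeOH/H2O 10:1, 60 °C
Reagents that add atoms: 2,2-dimethoxypropane (COC(C)(C)OC)
Why: Acid-catalysed transacetalization puts the isopropylidene group on the only cis-vicinal diol (O3/O4) as the thermodynamically favoured dioxolane, and the acyclic mixed acetal that forms at O6 is hydrolysed selectively in warm aqueous methanol because it is far more labile than the cyclic acetal.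

Step 2
Reactants: 3 phenyl 3,4-O-isopropylidene-1-thio-β-D-galactopyranoside
Product: 4 phenyl 6-O-(tert-butyldimethylsilyl)-3,4-O-isopropylidene-1-thio-β-D-galactopyranoside
Conditions: TBSCl, imidazole, DMF, 0 °C
Reagents that add atoms: tert-butyldimethylsilyl chloride (CC(C)(C)[Si](C)(C)Cl)
Why: Silyl ether formation is much faster at the primary 6-OH than at the hindered secondary 2-OH, so one equivalent of TBSCl should give the 6-O-silyl ether alone.

Step 3
Reactants: 4 phenyl 6-O-(tert-butyldimethylsilyl)-3,4-O-isopropylidene-1-thio-β-D-galactopyranoside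
Product: 5 phenyl 6-O-(tert-butyldimethylsilyl)-3,4-O-isopropylidene-2-O-methyl-1-thio-β-D-galactopyranoside
Conditions: NaH, MeI, THF, 0 °C → rt
Reagents that add atoms: iodomethane (CI)
Why: Williamson etherification of the single free hydroxyl, under which the thioglycoside, silyl ether and acetonide are stable.

Step 4
Reactants: 5 phenyl 6-O-(tert-butyldimethylsilyl)-3,4-O-isopropylidene-2-O-methyl-1-thio-β-D-galactopyranoside
Product: 6 6-O-(tert-butyldimethylsilyl)-3,4-O-isopropylidene-2-O-methyl-D-galactopyranose (lactol; anomeric mixture)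
Conditions: NBS, NaHCO3, acetone/H2O 9:1, −15 → 0 °C
Reagents that add atoms: water (O)
Why: Oxidative thioglycoside hydrolysis, in which NBS turns the sulfide into a bromosulfonium leaving group and water captures the oxocarbenium ion, the bicarbonate buffer protecting the acetonide and silyl ether.

Step 5
Reactants: 6 6-O-(tert-butyldimethylsilyl)-3,4-O-isopropylidene-2-O-methyl-D-galactopyranose
Product: 7 6-O-(tert-butyldimethylsilyl)-3,4-O-isopropylidene-2-O-methyl-D-galactono-1,5-lactone
Conditions: Dess–Martin periodinane, pyridine, CH2Cl2, rt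
Reagents that add atoms: none
Why: Dess–Martin oxidation of the hemiacetal hydroxyl gives the 1,5-lactone under neutral conditions that should not epimerize C2.

Step 6
Reactants: 7 6-O-(tert-butyldimethylsilyl)-3,4-O-isopropylidene-2-O-methyl-D-galactono-1,5-lactone
Product: 8 6-O-(tert-butyldimethylsilyl)-3,4-O-isopropylidene-N-methoxy-N-methyl-2-O-methyl-D-galactonamide (open chain; only O5–H free)
Conditions: MeNH(OMe)·HCl, AlMe3, CH2Cl2, 0 °C → rt; aq. potassium sodium tartrate
Reagents that add atoms: N,O-dimethylhydroxylamine hydrochloride (CNOC.Cl)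
Why: Weinreb aminolysis, in which the weakly basic aluminium amide formed from AlMe3 and the amine hydrochloride opens the lactone without β-elimination at C2/C3 and leaves O5–H as the only free hydroxyl of an open-chain compound.

Step 7
Reactants: 8 6-O-(tert-butyldimethylsilyl)-3,4-O-isopropylidene-N-methoxy-N-methyl-2-O-methyl-D-galactonamide
Product: 9 6-O-(tert-butyldimethylsilyl)-3,4-O-isopropylidene-N-methoxy-N-methyl-2-O-methyl-L-arabino-hex-5-ulosonamide (C5 ketone)
Conditions: Dess–Martin periodinane, pyridine, CH2Cl2, 0 °C → rt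
Reagents that add atoms: none
Why: Dess–Martin oxidation of the only secondary alcohol gives the C5 ketone under buffered conditions that should not epimerize C4.

Step 8
Reactants: 9 6-O-(tert-butyldimethylsilyl)-3,4-O-isopropylidene-N-methoxy-N-methyl-2-O-methyl-L-arabino-hex-5-ulosonamide
Product: 10 6-O-(tert-butyldimethylsilyl)-5-deoxy-3,4-O-isopropylidene-N-methoxy-N-methyl-2-O-methyl-5-methylidene-L-arabino-hexonamide
Conditions: Ph3PCH3Br, KN(SiMe3)2, THF, −78 → 0 °C
Reagents that add atoms: methyltriphenylphosphonium bromide (C[P+](c1ccccc1)(c1ccccc1)c1ccccc1.[Br-])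
Why: Wittig methylenation, in which the unstabilized ylide attacks the ketone far faster than the Weinreb amide and, at low temperature, faster than it enolizes the ketone toward C4.

Step 9
Reactants: 10 6-O-(tert-butyldimethylsilyl)-5-deoxy-3,4-O-isopropylidene-N-methoxy-N-methyl-2-O-methyl-5-methylidene-L-arabino-hexonamide; 11 vinylmagnesium bromide
Product: 13 8-O-(tert-butyldimethylsilyl)-1,2,7-trideoxy-5,6-O-isopropylidene-4-O-methyl-7-methylidene-L-arabino-oct-1-en-3-ulose (vinyl ketone), via magnesium hemiaminal chelate 12 (not isolated)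
Conditions: THF, −78 → −20 °C; inverse quench into cold aq. NH4Cl
Reagents that add atoms: none
Why: Weinreb ketone synthesis, in which a single vinyl group adds because the five-membered magnesium chelate is stable until the cold inverse quench, which releases the enone and keeps the liberated amine protonated so that it does not add back in a conjugate sense.

Step 10
Reactants: 13 8-O-(tert-butyldimethylsilyl)-1,2,7-trideoxy-5,6-O-isopropylidene-4-O-methyl-7-methylidene-L-arabino-oct-1-en-3-ulose
Product: 14 8-O-(tert-butyldimethylsilyl)-1,2,7-trideoxy-5,6-O-isopropylidene-4-O-methyl-7-methylidene-L-manno-oct-1-enitol ((3S)-allylic alcohol; 3-OH/4-OMe erythro)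
Conditions: Zn(BH4)2, Et2O, −30 °C
Reagents that add atoms: none
Why: Chelation-controlled (Cram chelate) 1,2-reduction, in which zinc bridges the carbonyl oxygen and the adjacent methoxy oxygen and hydride enters from the face of the chelate that carries C4–H, which should set the new C3 stereocentre as S (3-OH/4-OMe erythro, the cis relationship of ring C3/C4).

Step 11
Reactants: 14 8-O-(tert-butyldimethylsilyl)-1,2,7-trideoxy-5,6-O-isopropylidene-4-O-methyl-7-methylidene-L-manno-oct-1-enitol
Product: 15 3,8-di-O-(tert-butyldimethylsilyl)-1,2,7-trideoxy-5,6-O-isopropylidene-4-O-methyl-7-methylidene-L-manno-oct-1-enitol (1,7-diene)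
Conditions: TBSOTf, 2,6-lutidine, CH2Cl2, −78 → 0 °C
Reagents that add atoms: tert-butyldimethylsilyl trifluoromethanesulfonate (CC(C)(C)[Si](C)(C)OS(=O)(=O)C(F)(F)F)
Why: Silylation with the silyl triflate protects the hindered secondary allylic alcohol under non-acidic conditions.

Step 12
Reactants: 15 3,8-di-O-(tert-butyldimethylsilyl)-1,2,7-trideoxy-5,6-O-isopropylidene-4-O-methyl-7-methylidene-L-manno-oct-1-enitol
Product: 16 1-[(tert-butyldimethylsilyloxy)methyl]-3-(tert-butyldimethylsilyloxy)-5,6-(isopropylidenedioxy)-4-methoxycyclohex-1-ene (C3–O and C4–OMe on one face; C5–O and C6–O on the other; configured as in 27)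
Conditions: second-generation Hoveyda–Grubbs catalyst RuCl2(H2IMes)(=CH-C6H4-2-OiPr) (5–10 mol%), toluene (0.005 M), 80 °C, Ar sparge
Reagents that add atoms: none
Why: The ruthenium benzylidene exchanges its chelating isopropoxystyrene ligand for the monosubstituted vinyl group on C3, the new alkylidene adds across the 1,1-disubstituted alkene on C6 to give a ruthenacyclobutane, and cycloreversion forms the C1=C2 bond while the methylidene carrier releases ethylene (Chauvin mechanism). The closest known reaction type is ring-closing metathesis of carbohydrate-derived 1,7-dienes with one 1,1-disubstituted alkene to carbasugar cyclohexenes. The six-membered carbocycle is closed by joining the two inner alkene carbons of the octa-1,7-diene chain, so the ring contains the new trisubstituted alkene. No stereocentre is formed or touched; C3 (from the chelation-controlled reduction) and C4–C6 (from galactose) are carried through unchanged. The step needs cyclization to outrun intermolecular metathesis through the vinyl group, which high dilution, removal of ethylene and the cis-fused dioxolane on C5/C6 (it turns the two chain ends toward each other) should secure. Double-bond migration is not expected and can be suppressed with 1,4-benzoquinone if it appears.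

Step 13
Reactants: 16 1-[(tert-butyldimethylsilyloxy)methyl]-3-(tert-butyldimethylsilyloxy)-5,6-(isopropylidenedioxy)-4-methoxycyclohex-1-ene
Product: 17 [3-(tert-butyldimethylsilyloxy)-5,6-(isopropylidenedioxy)-4-methoxycyclohex-1-en-1-yl]methanol
Conditions: HF·pyridine, pyridine, THF, 0 °C
Reagents that add atoms: none
Why: Selective desilylation, in which buffered HF·pyridine cleaves the unhindered primary allylic silyl ether much faster than the secondary one flanked by C2 and C4 and does not touch the acetonide.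

Step 14
Reactants: 17 [3-(tert-butyldimethylsilyloxy)-5,6-(isopropylidenedioxy)-4-methoxycyclohex-1-en-1-yl]methanol
Product: 18 3-(tert-butyldimethylsilyloxy)-5,6-(isopropylidenedioxy)-4-methoxycyclohex-1-ene-1-carbaldehyde
Conditions: MnO2, CH2Cl2, rt
Reagents that add atoms: none
Why: MnO2 oxidation of the primary allylic alcohol stops at the enal under neutral heterogeneous conditions.

Step 15
Reactants: 18 3-(tert-butyldimethylsilyloxy)-5,6-(isopropylidenedioxy)-4-methoxycyclohex-1-ene-1-carbaldehyde
Product: 19 1-ethynyl-3-(tert-butyldimethylsilyloxy)-5,6-(isopropylidenedioxy)-4-methoxycyclohex-1-ene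
Conditions: MeC(O)C(N2)P(O)(OMe)2, K2CO3, MeOH, 0 °C → rt
Reagents that add atoms: dimethyl (1-diazo-2-oxopropyl)phosphonate (COP(=O)(OC)C(=[N+]=[N-])C(C)=O)
Why: Ohira–Bestmann (Seyferth–Gilbert) homologation, in which methanolysis of the reagent frees the diazomethylphosphonate anion, this adds to the aldehyde, and loss of dimethyl phosphate and N2 with a 1,2-hydrogen shift gives the terminal alkyne, conjugate addition of methanol being unlikely to compete on an α-substituted cyclic enal.

Step 16
Reactants: 20 2-methylbut-3-yn-2-ol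
Product: 21 (E)-2-methyl-4-(tributylstannyl)but-3-en-2-ol
Conditions: Bu3SnH, PdCl2(PPh3)2 (cat.), THF, 0 °C → rt
Reagents that add atoms: tributyltin hydride (CCCC[SnH](CCCC)CCCC)
Why: Palladium-catalysed syn-hydrostannation, in which tin goes to the terminal carbon away from the bulky tertiary carbinol and should give mainly the (E)-vinylstannane, any internal regioisomer being removed by chromatography.

Step 17
Reactants: 21 (E)-2-methyl-4-(tributylstannyl)but-3-en-2-ol; 22 2,3-dibromoprop-1-ene
Product: 23 (E)-6-bromo-2-methylhepta-3,6-dien-2-ol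
Conditions: Pd2(dba)3 (cat.), AsPh3, THF, 50 °C (excess 22)
Reagents that add atoms: none
Why: Stille coupling, in which the allylic C–Br bond adds to zerovalent palladium much faster than the vinylic one, both termini of the 2-bromoallyl unit give the same product, and the vinyl group is transferred from tin with retention of the E geometry.

Step 18
Reactants: 19 1-ethynyl-3-(tert-butyldimethylsilyloxy)-5,6-(isopropylidenedioxy)-4-methoxycyclohex-1-ene; 23 (E)-6-bromo-2-methylhepta-3,6-dien-2-ol
Product: 24 1-[(5E)-7-hydroxy-7-methyl-3-methylideneoct-5-en-1-yn-1-yl]-3-(tert-butyldimethylsilyloxy)-5,6-(isopropylidenedioxy)-4-methoxycyclohex-1-ene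
Conditions: PdCl2(PPh3)2 (cat.), CuI (cat.), Et3N, THF, rt → 40 °C, degassed
Reagents that add atoms: none
Why: Sonogashira coupling of the terminal alkyne with the 2-bromoalkene joins Cb to the side chain under mild amine conditions that the tertiary alcohol, silyl ether and acetonide tolerate.

Step 19
Reactants: 24 1-[(5E)-7-hydroxy-7-methyl-3-methylideneoct-5-en-1-yn-1-yl]-3-(tert-butyldimethylsilyloxy)-5,6-(isopropylidenedioxy)-4-methoxycyclohex-1-ene
Product: 25 3-[(5E)-7-hydroxy-7-methyl-3-methylideneoct-5-en-1-yn-1-yl]-4,5-(isopropylidenedioxy)-6-methoxycyclohex-2-en-1-ol (ring C3 alcohol)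
Conditions: TBAF, THF, 0 °C → rt
Reagents that add atoms: none
Why: Fluoride-mediated desilylation frees the C3 hydroxyl without affecting the acetonide or the enyne.

Step 20
Reactants: 25 3-[(5E)-7-hydroxy-7-methyl-3-methylideneoct-5-en-1-yn-1-yl]-4,5-(isopropylidenedioxy)-6-methoxycyclohex-2-en-1-ol
Product: 26 3-[(5E)-7-hydroxy-7-methyl-3-methylideneoct-5-en-1-yn-1-yl]-4,5-(isopropylidenedioxy)-6-methoxycyclohex-2-en-1-yl acetate
Conditions: Ac2O, pyridine, DMAP (cat.), CH2Cl2, 0 °C
Reagents that add atoms: acetic anhydride (CC(=O)OC(C)=O)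
Why: Acylation discriminates the secondary allylic C3 hydroxyl from the tertiary side-chain hydroxyl, which should not react at 0 °C with catalytic DMAP.

Step 21
Reactants: 26 3-[(5E)-7-hydroxy-7-methyl-3-methylideneoct-5-en-1-yn-1-yl]-4,5-(isopropylidenedioxy)-6-methoxycyclohex-2-en-1-yl acetate
Product: 27 (1S,4S,5S,6R)-4,5-dihydroxy-6-methoxy-3-[(5E)-7-hydroxy-7-methyl-3-methylideneoct-5-en-1-yn-1-yl]cyclohex-2-en-1-yl acetate (CNP0546270.2)
Conditions: AcOH/H2O 4:1, rt → 40 °C
Reagents that add atoms: none
Why: Acid-catalysed acetal hydrolysis of the cis-fused dioxolane in weak aqueous acid, where the C4 methyl ether blocks 1,2-acetyl migration and the tertiary allylic alcohol and allylic acetate should not ionize.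

**Compound list**

1 | phenyl 1-thio-β-D-galactopyranoside | c1ccccc1S[C@H]1[C@H](O)[C@@H](O)[C@@H](O)[C@@H](CO)O1 | starting material
2 | phenyl 3,4-O-isopropylidene-6-O-(2-methoxypropan-2-yl)-1-thio-β-D-galactopyranoside | c1ccccc1S[C@H]1[C@H](O)[C@@H]2[C@@H](OC(C)(C)O2)[C@@H](COC(C)(C)OC)O1 | intermediate (not isolated)
3 | phenyl 3,4-O-isopropylidene-1-thio-β-D-galactopyranoside | c1ccccc1S[C@H]1[C@H](O)[C@@H]2[C@@H](OC(C)(C)O2)[C@@H](CO)O1 | intermediate
4 | phenyl 6-O-(tert-butyldimethylsilyl)-3,4-O-isopropylidene-1-thio-β-D-galactopyranoside | c1ccccc1S[C@H]1[C@H](O)[C@@H]2[C@@H](OC(C)(C)O2)[C@@H](CO[Si](C)(C)C(C)(C)C)O1 | intermediate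
5 | phenyl 6-O-(tert-butyldimethylsilyl)-3,4-O-isopropylidene-2-O-methyl-1-thio-β-D-galactopyranoside | c1ccccc1S[C@H]1[C@H](OC)[C@@H]2[C@@H](OC(C)(C)O2)[C@@H](CO[Si](C)(C)C(C)(C)C)O1 | intermediate
6 | 6-O-(tert-butyldimethylsilyl)-3,4-O-isopropylidene-2-O-methyl-D-galactopyranose (lactol, anomeric mixture) | OC1[C@H](OC)[C@@H]2[C@@H](OC(C)(C)O2)[C@@H](CO[Si](C)(C)C(C)(C)C)O1 | intermediate
7 | 6-O-(tert-butyldimethylsilyl)-3,4-O-isopropylidene-2-O-methyl-D-galactono-1,5-lactone | O=C1[C@H](OC)[C@@H]2[C@@H](OC(C)(C)O2)[C@@H](CO[Si](C)(C)C(C)(C)C)O1 | intermediate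
8 | 6-O-(tert-butyldimethylsilyl)-3,4-O-isopropylidene-N-methoxy-N-methyl-2-O-methyl-D-galactonamide (5-OH free) | CON(C)C(=O)[C@H](OC)[C@@H]1[C@@H](OC(C)(C)O1)[C@H](O)CO[Si](C)(C)C(C)(C)C | intermediate
9 | 6-O-(tert-butyldimethylsilyl)-3,4-O-isopropylidene-N-methoxy-N-methyl-2-O-methyl-L-arabino-hex-5-ulosonamide | CON(C)C(=O)[C@H](OC)[C@@H]1[C@@H](OC(C)(C)O1)C(=O)CO[Si](C)(C)C(C)(C)C | intermediate
10 | 6-O-(tert-butyldimethylsilyl)-5-deoxy-3,4-O-isopropylidene-N-methoxy-N-methyl-2-O-methyl-5-methylidene-L-arabino-hexonamide | CON(C)C(=O)[C@H](OC)[C@@H]1[C@@H](OC(C)(C)O1)C(=C)CO[Si](C)(C)C(C)(C)C | intermediate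
11 | vinylmagnesium bromide | C=C[Mg]Br | starting material
12 | bromomagnesium salt of the N-methoxy-N-methyl hemiaminal formed from 10 and 11 (tetrahedral adduct, new centre undefined) | C=CC(O[Mg]Br)(N(C)OC)[C@H](OC)[C@@H]1[C@@H](OC(C)(C)O1)C(=C)CO[Si](C)(C)C(C)(C)C | intermediate (not isolated)
13 | 8-O-(tert-butyldimethylsilyl)-1,2,7-trideoxy-5,6-O-isopropylidene-4-O-methyl-7-methylidene-L-arabino-oct-1-en-3-ulose | C=CC(=O)[C@H](OC)[C@@H]1[C@@H](OC(C)(C)O1)C(=C)CO[Si](C)(C)C(C)(C)C | intermediate
14 | 8-O-(tert-butyldimethylsilyl)-1,2,7-trideoxy-5,6-O-isopropylidene-4-O-methyl-7-methylidene-L-manno-oct-1-enitol ((3S)-alcohol) | C=C[C@H](O)[C@H](OC)[C@@H]1[C@@H](OC(C)(C)O1)C(=C)CO[Si](C)(C)C(C)(C)C | intermediate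
15 | 3,8-di-O-(tert-butyldimethylsilyl)-1,2,7-trideoxy-5,6-O-isopropylidene-4-O-methyl-7-methylidene-L-manno-oct-1-enitol | C=C[C@H](O[Si](C)(C)C(C)(C)C)[C@H](OC)[C@@H]1[C@@H](OC(C)(C)O1)C(=C)CO[Si](C)(C)C(C)(C)C | intermediate
16 | 1-[(tert-butyldimethylsilyloxy)methyl]-3-(tert-butyldimethylsilyloxy)-5,6-(isopropylidenedioxy)-4-methoxycyclohex-1-ene (configured as in 27) | CC(C)(C)[Si](C)(C)OCC1=C[C@H](O[Si](C)(C)C(C)(C)C)[C@H](OC)[C@@H]2[C@H]1OC(C)(C)O2 | intermediate
17 | [3-(tert-butyldimethylsilyloxy)-5,6-(isopropylidenedioxy)-4-methoxycyclohex-1-en-1-yl]methanol | OCC1=C[C@H](O[Si](C)(C)C(C)(C)C)[C@H](OC)[C@@H]2[C@H]1OC(C)(C)O2 | intermediate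
18 | 3-(tert-butyldimethylsilyloxy)-5,6-(isopropylidenedioxy)-4-methoxycyclohex-1-ene-1-carbaldehyde | O=CC1=C[C@H](O[Si](C)(C)C(C)(C)C)[C@H](OC)[C@@H]2[C@H]1OC(C)(C)O2 | intermediate
19 | 1-ethynyl-3-(tert-butyldimethylsilyloxy)-5,6-(isopropylidenedioxy)-4-methoxycyclohex-1-ene | C#CC1=C[C@H](O[Si](C)(C)C(C)(C)C)[C@H](OC)[C@@H]2[C@H]1OC(C)(C)O2 | intermediate
20 | 2-methylbut-3-yn-2-ol | CC(C)(O)C#C | starting material
21 | (E)-2-methyl-4-(tributylstannyl)but-3-en-2-ol | CCCC[Sn](CCCC)(CCCC)/C=C/C(C)(C)O | intermediate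
22 | 2,3-dibromoprop-1-ene | C=C(Br)CBr | starting material
23 | (E)-6-bromo-2-methylhepta-3,6-dien-2-ol | C=C(Br)C/C=C/C(C)(C)O | intermediate
24 | 1-[(5E)-7-hydroxy-7-methyl-3-methylideneoct-5-en-1-yn-1-yl]-3-(tert-butyldimethylsilyloxy)-5,6-(isopropylidenedioxy)-4-methoxycyclohex-1-ene | C=C(C#CC1=C[C@H](O[Si](C)(C)C(C)(C)C)[C@H](OC)[C@@H]2[C@H]1OC(C)(C)O2)C/C=C/C(C)(C)O | intermediate
25 | 3-[(5E)-7-hydroxy-7-methyl-3-methylideneoct-5-en-1-yn-1-yl]-4,5-(isopropylidenedioxy)-6-methoxycyclohex-2-en-1-ol | C=C(C#CC1=C[C@H](O)[C@H](OC)[C@@H]2[C@H]1OC(C)(C)O2)C/C=C/C(C)(C)O | intermediate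
26 | 3-[(5E)-7-hydroxy-7-methyl-3-methylideneoct-5-en-1-yn-1-yl]-4,5-(isopropylidenedioxy)-6-methoxycyclohex-2-en-1-yl acetate | C=C(C#CC1=C[C@H](OC(C)=O)[C@H](OC)[C@@H]2[C@H]1OC(C)(C)O2)C/C=C/C(C)(C)O | intermediate
27 | (1S,4S,5S,6R)-4,5-dihydroxy-6-methoxy-3-[(5E)-7-hydroxy-7-methyl-3-methylideneoct-5-en-1-yn-1-yl]cyclohex-2-en-1-yl acetate | C=C(C#CC1=C[C@H](OC(C)=O)[C@H](OC)[C@@H](O)[C@H]1O)C/C=C/C(C)(C)O | target

**Count**

Total steps: 21 (19 in the main line, 2 for bromodiene 23).
Longest linear sequence: 19 steps (steps 1–15 and 18–21).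

**Steps most likely to fail**

Step 12 (ring-closing metathesis). Closure may lose to intermolecular metathesis through the unhindered end of the vinyl group, or the catalyst may load slowly next to the bulky C3 silyl ether and decay before the hindered 1,1-disubstituted alkene is engaged. The fallback inverts the order of silylation and ring closure, so that a different, less hindered substrate is cyclized. It sets out from dienol 14. Metathesis of the free allylic alcohol (same catalyst, CH2Cl2, 40 °C, high dilution) should be easier, because a hydroxyl group next to the initiating alkene is known to speed up loading of ruthenium and no silyl group crowds it. It should give 1-[(tert-butyldimethylsilyloxy)methyl]-5,6-(isopropylidenedioxy)-4-methoxycyclohex-1-en-3-ol F1. Silylation (TBSOTf, 2,6-lutidine, CH2Cl2) then comes back to the route at 16.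

Step 10 (chelation-controlled reduction). Facial selectivity may erode if zinc chelates the C5 dioxolane oxygen instead of the C4 methoxy group, or if non-chelated Felkin–Anh delivery competes; the (3R)-epimer would then form alongside 14. The fallback corrects the centre by inversion instead of relying on the reduction alone. It sets out from 13: the (3R)-alcohol F2 that the reduction forms is separated and subjected to Mitsunobu inversion (4-nitrobenzoic acid, PPh3, DIAD, THF, 0 °C) to give the (3S)-4-nitrobenzoate F3. Methanolysis (K2CO3, MeOH) comes back to the route at 14.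

Step 21 (acetonide hydrolysis). Under the aqueous acid, ionization of the tertiary allylic alcohol of the side chain (allylic transposition or dehydration) or solvolysis of the allylic acetate may compete with acetal hydrolysis. The fallback moves the acid step in front of the coupling, so that the acid never meets the side chain. It sets out from enyne 19: TBAF in THF gives 3-ethynyl-4,5-(isopropylidenedioxy)-6-methoxycyclohex-2-en-1-ol F4. Ac2O/pyridine/DMAP gives the corresponding acetate F5, and AcOH/H2O gives 3-ethynyl-4,5-dihydroxy-6-methoxycyclohex-2-en-1-yl acetate F6. Sonogashira coupling of F6 with 23 (PdCl2(PPh3)2, CuI, Et3N, THF, rt) then comes back to the route at the target 27.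

**Further compounds**

F1 | step 12 | 1-[(tert-butyldimethylsilyloxy)methyl]-5,6-(isopropylidenedioxy)-4-methoxycyclohex-1-en-3-ol (configured as in 16) | CC(C)(C)[Si](C)(C)OCC1=C[C@H](O)[C@H](OC)[C@@H]2[C@H]1OC(C)(C)O2
F2 | step 10 | (3R)-epimer of 14 (3-OH/4-OMe threo) | C=C[C@@H](O)[C@H](OC)[C@@H]1[C@@H](OC(C)(C)O1)C(=C)CO[Si](C)(C)C(C)(C)C
F3 | step 10 | 3-O-(4-nitrobenzoyl) derivative of 14 ((3S)-ester) | C=C[C@H](OC(=O)c1ccc(cc1)[N+](=O)[O-])[C@H](OC)[C@@H]2[C@@H](OC(C)(C)O2)C(=C)CO[Si](C)(C)C(C)(C)C
F4 | step 21 | 3-ethynyl-4,5-(isopropylidenedioxy)-6-methoxycyclohex-2-en-1-ol (configured as in 19) | C#CC1=C[C@H](O)[C@H](OC)[C@@H]2[C@H]1OC(C)(C)O2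
F5 | step 21 | 3-ethynyl-4,5-(isopropylidenedioxy)-6-methoxycyclohex-2-en-1-yl acetate | C#CC1=C[C@H](OC(C)=O)[C@H](OC)[C@@H]2[C@H]1OC(C)(C)O2
F6 | step 21 | 3-ethynyl-4,5-dihydroxy-6-methoxycyclohex-2-en-1-yl acetate (configured as in 27) | C#CC1=C[C@H](OC(C)=O)[C@H](OC)[C@@H](O)[C@H]1O
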